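The numbers are assumed, and the outcome is calculated.

You bet that nucleophile would outrun self-condensation; I reckoned the race as a tie first.

    electrophile + nucleophile → acid + target + leaving group (k1 = 0.16 M⁻¹ s⁻¹)
    protonated nucleophile ⇌ nucleophile + acid, settled at all times (K2 = 2.0 × 10⁻⁷ M)
    buffer acid ⇌ buffer base + acid, settled at all times (K3 = 5.0 × 10⁻⁹ M)
    electrophile + target → side product (k4 = 0.25 M⁻¹ s⁻¹)
    2 electrophile → self-condensation product (k5 = 0.24 M⁻¹ s⁻¹)

electrophile 39 mM; nucleophile 3.00 equiv (fed, over 1.0 min); buffer base 2.00 equiv; buffer acid 0.300 equiv; time 1.0 min

- part of the electrophile that has reacted at 1.0 min
- pH of the solution at 1.0 min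

- acid is the free proton; pH is minus the decimal logarithm of its molar concentration
- a species is counted by the electrophile in it: one side product or self-condensation product counts as two
- where a step has two of a species, its rate is k times that concentration squared, and two are used at each turn
- run time (flask): 1.0 min

- I took the symmetric case, S = 1, as the zero of the scale. S, a selectivity factor, was the electrophile taken per second by nucleophile over that taken by self-condensation.
- The whole nucleophile charge against fresh electrophile gave 1.00; this ratio, which the electrophile concentration cancels from, was my tie number.
- With a tie, I could drop neither route, so I multiplied two survivals.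
- Nucleophile, rising steadily from nothing, averaged half its charge, so its route left exp(−G) of the electrophile, with G = 0.562.
- Self-condensation by itself left one over one plus D, with D = 1.12.
- Together they gave 73.1% reacted; I made no pH figure.
- The forecast gave 71% (66% to 76%), lower than mine, and pH 8.82 (8.75 to 8.9), holding that electrophile is “lost mainly to self-condensation early on”.
- The flask gave 71.0% reacted and pH 8.83.
- S in this flask had reached 3.1 at 1.00 min, above the tie number, yet it held more self-condensation product, 43.8%, than target, 22.4%. With 1.20 equiv of nucleophile, the neighbour flask's tie number fell to 0.400, and the same product of survivals gave 62.4% reacted. That flask had 61.1% reacted, its S was still 0.928 at 1.00 min, and it held 10.0% target against 48.7% self-condensation product.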